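**Retrosynthetic overview**
1. Target 19 comes from 16 by chelation-guided cleavage of the 5-OMe and hydrogenolysis of four benzyl ethers. 16 comes from 3-iodoflavone 12 by turning C3–I into C3–OH (Mg, then B, then peroxide) and O-methylation.
2. Feature used: ring C has a tetrasubstituted C2=C3 bond with oxygen on C3. In ring A both neighbours of C4a (C5 and C8a) carry oxygen, and C6 and C8 carry the same OMe on either side of C7–O. Ring A plus C4 is therefore a mirror-symmetric 4-alkoxy-2,3,5,6-tetramethoxybenzoyl unit.
3. Key disconnection O1–C2 (with C3–I): 12 comes from ynone 10 by ICl-triggered 6-endo-dig closure. Ring C is the only ring made; rings A and B are bought as arenes.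
4. 10 comes from the C4–C3 bond, by acyl Sonogashira coupling of acid chloride 9 with arylacetylene 8. 9 comes from syringic acid 1 (ester, benzyl ether, C2/C6 dibromide, double copper methoxylation, saponification). 8 comes from aldehyde 7 by one-carbon homologation.

Key step: step 8

Remark on the chemistry: the target has no stereocentre, so no configuration has to be set. Compounds 1 and 7 are taken as catalogue chemicals.

**Step 1**
Reactants: 1 syringic acid
Product: 2 methyl 4-hydroxy-3,5-dimethoxybenzoate
Conditions: MeOH, cat. H2SO4, reflux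
Reagents that add atoms: methanol, CO
Why: Fischer esterification of an unhindered benzoic acid in excess methanol should leave the phenol untouched, and it gives the methyl ester for which exchange with methoxide in step 4 is degenerate.

**Step 2**
Reactants: 2 methyl 4-hydroxy-3,5-dimethoxybenzoate
Product: 3 methyl 4-(benzyloxy)-3,5-dimethoxybenzoate
Conditions: BnBr, K2CO3, DMF, 60 °C
Reagents that add atoms: benzyl bromide, BrCc1ccccc1
Why: Williamson ether synthesis on the only acidic OH installs a group that should tolerate bromine, methoxide, ICl and a Grignard reagent and that leaves at the end by hydrogenolysis.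

**Step 3**
Reactants: 3 methyl 4-(benzyloxy)-3,5-dimethoxybenzoate
Product: 4 methyl 4-(benzyloxy)-2,6-dibromo-3,5-dimethoxybenzoate
Conditions: Br2 (2.5 equiv), NaOAc, AcOH, dark, rt → 50 °C
Reagents that add atoms: bromine, BrBr
Why: In this electrophilic aromatic bromination C2 and C6 are the only free positions of the benzoate ring, each lies ortho to one OMe and para to the other, both are far more activated than the benzyl phenyl ring, and NaOAc buffers HBr so that the benzyl ether should persist.

**Step 4**
Reactants: 4 methyl 4-(benzyloxy)-2,6-dibromo-3,5-dimethoxybenzoate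
Product: 5 methyl 4-(benzyloxy)-2,3,5,6-tetramethoxybenzoate
Conditions: NaOMe (30% in MeOH, excess), CuBr (0.3 equiv), DMF, 110 °C, N2
Reagents that add atoms: sodium methoxide, [Na+].[O-]C
Why: Ullmann-type copper-catalysed methoxylation of aryl bromides is established for bromides flanked by oxygen substituents, the neighbouring ester can hold the copper near each C–Br bond, and benzyl and methyl ethers are inert to methoxide.

**Step 5**
Reactants: 5 methyl 4-(benzyloxy)-2,3,5,6-tetramethoxybenzoate
Product: 6 4-(benzyloxy)-2,3,5,6-tetramethoxybenzoic acid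
Conditions: KOH (excess), EtOH/H2O, reflux; then 1 M HCl, 0 °C
Reagents that add atoms: potassium hydroxide, [K+].[OH-]
Why: Saponification of the doubly ortho-substituted ester needs excess base and prolonged heating, nothing else in 5 is base-labile, and cold acidification avoids protodecarboxylation of the electron-rich acid.

**Step 6**
Reactants: 7 3,4,5-tris(benzyloxy)benzaldehyde
Product: 8 1,2,3-tris(benzyloxy)-5-ethynylbenzene
Conditions: dimethyl (1-diazo-2-oxopropyl)phosphonate, K2CO3, MeOH/THF, rt
Reagents that add atoms: dimethyl (1-diazo-2-oxopropyl)phosphonate, CC(=O)C(=[N+]=[N-])P(=O)(OC)OC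
Why: The Ohira–Bestmann variant of the Seyferth–Gilbert homologation converts a non-enolisable aryl aldehyde into the terminal alkyne in one mild basic operation that benzyl ethers tolerate.

**Step 7**
Reactants: 6 4-(benzyloxy)-2,3,5,6-tetramethoxybenzoic acid; 8 1,2,3-tris(benzyloxy)-5-ethynylbenzene
Product: 10 1-[4-(benzyloxy)-2,3,5,6-tetramethoxyphenyl]-3-[3,4,5-tris(benzyloxy)phenyl]prop-2-yn-1-one, via acid chloride 9 (not isolated)
Conditions: (COCl)2, cat. DMF, CH2Cl2, 0 °C → rt, evaporate; then 8, PdCl2(PPh3)2 (2 mol %), CuI (4 mol %), Et3N, THF, rt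
Reagents that add atoms: oxalyl chloride, O=C(Cl)C(=O)Cl (chlorine of 9 only)
Why: Vilsmeier-type activation gives the aroyl chloride, and in the acyl Sonogashira coupling its C–Cl bond adds to zerovalent palladium, the copper acetylide of 8 transmetalates, and reductive elimination forms C4–C3 at room temperature, where decarbonylation should not compete.

**Step 8**
Reactants: 10 1-[4-(benzyloxy)-2,3,5,6-tetramethoxyphenyl]-3-[3,4,5-tris(benzyloxy)phenyl]prop-2-yn-1-one
Product: 12 7-(benzyloxy)-3-iodo-5,6,8-trimethoxy-2-[3,4,5-tris(benzyloxy)phenyl]chromen-4-one, via O1-methyloxonium chloride 11 (not isolated)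
Conditions: ICl (1.2 equiv), CH2Cl2, −78 °C; aq. Na2S2O3
Reagents that add atoms: iodine monochloride, ClI
Why: ICl delivers I+ to the triple bond of 10, the developing positive charge sits on the alkyne carbon bonded to ring B (stabilised by the 4'-benzyloxy group and remote from the carbonyl), the oxygen of one ortho methoxy group attacks this carbon anti to iodine to give methyloxonium 11, and chloride then removes the methyl group by SN2 to leave neutral 12. The closest known reaction type is the ICl-induced iodocyclisation of 2-methoxyaryl alkynyl ketones to 3-iodochromones and 3-iodoflavones, applied here to a more heavily oxygenated member of that class. Ring C, the only ring formed, closes in the 6-endo-dig mode with formation of O1–C2 and C3–I, whereas the 5-exo-dig mode would require attack at the carbon alpha to the carbonyl, where cationic character is least, and would lead to an aurone skeleton. No stereocentre is created. No choice between the two ortho methoxy groups arises, because ring A of 10 has a mirror plane through C1 and C4, so either closure gives 12 and the spectator ortho methoxy group ends as the 5-OMe peri to C4=O. Chemoselectivity for the alkyne over arene iodination is required and is secured because ring A has no C–H, C2'–H and C6'–H of ring B are deactivated by conjugation with the ynone, and a small excess of ICl at −78 °C should leave ring B and the benzyl ethers untouched.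

**Step 9**
Reactants: 12 7-(benzyloxy)-3-iodo-5,6,8-trimethoxy-2-[3,4,5-tris(benzyloxy)phenyl]chromen-4-one
Product: 15 7-(benzyloxy)-3-hydroxy-5,6,8-trimethoxy-2-[3,4,5-tris(benzyloxy)phenyl]chromen-4-one, via 3-chloromagnesio flavone 13 (not isolated), via flavon-3-yl dimethyl boronate 14 (not isolated)
Conditions: iPrMgCl·LiCl (1.15 equiv), THF, −40 °C; B(OMe)3, −40 → 0 °C; AcOH, 30% H2O2, 0 °C → rt
Reagents that add atoms: hydrogen peroxide, OO (oxygen on C3); isopropylmagnesium chloride, CC(C)[Mg]Cl (MgCl of 13 only); trimethyl borate, COB(OC)OC (B(OMe)2 of 14 only)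
Why: Iodine–magnesium exchange at the sp2 C3–I bond next to the pyrone carbonyl should outrun addition to the vinylogous ester at −40 °C, borate trapping and peroxide oxidation of a 3-metallated flavone is the established flavone-to-flavonol sequence, and this path avoids hot methoxide, which would attack C2 of a 3-halopyrone with ring opening or loss of iodine.

**Step 10**
Reactants: 15 7-(benzyloxy)-3-hydroxy-5,6,8-trimethoxy-2-[3,4,5-tris(benzyloxy)phenyl]chromen-4-one
Product: 16 7-(benzyloxy)-3,5,6,8-tetramethoxy-2-[3,4,5-tris(benzyloxy)phenyl]chromen-4-one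
Conditions: MeI, K2CO3, acetone, reflux
Reagents that add atoms: iodomethane, CI
Why: Williamson O-methylation of the acidic flavonol 3-OH, the only free hydroxyl in 15, is routine and leaves all other groups unchanged.

**Step 11**
Reactants: 16 7-(benzyloxy)-3,5,6,8-tetramethoxy-2-[3,4,5-tris(benzyloxy)phenyl]chromen-4-one
Product: 18 7-(benzyloxy)-5-hydroxy-3,6,8-trimethoxy-2-[3,4,5-tris(benzyloxy)phenyl]chromen-4-one, via dichloroaluminium 5-phenolate 17 (not isolated)
Conditions: AlCl3 (5 equiv), MeCN, rt → 40 °C; then 2 M HCl, 50 °C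
Reagents that add atoms: aluminium trichloride, Cl[Al](Cl)Cl (AlCl2 of 17 only)
Why: In this chelation-controlled Lewis acid ether cleavage aluminium binds C4=O and the peri 5-OMe in a six-membered chelate and chloride takes that methyl group, MeCN tempers AlCl3 so that the non-chelated methyl ethers, the 3-OMe (five-membered chelate only) and the benzyl ethers should remain, BCl3 is avoided because it strips aryl benzyl ethers already at −78 °C, and any benzyl group lost here would fall in step 12 anyway.

**Step 12**
Reactants: 18 7-(benzyloxy)-5-hydroxy-3,6,8-trimethoxy-2-[3,4,5-tris(benzyloxy)phenyl]chromen-4-one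
Product: 19 5,7,3',4',5'-pentahydroxy-3,6,8-trimethoxyflavone
Conditions: H2 (1 atm), 10% Pd/C, THF/MeOH, rt; filtration and concentration under N2
Reagents that add atoms: none
Why: Catalytic hydrogenolysis cleaves the four aryl benzyl ethers under neutral conditions that should not reduce the tetrasubstituted C2=C3 bond or the C4 carbonyl, and exclusion of air protects the pyrogallol ring B.

**Compound list**
1 | syringic acid | COc1cc(C(=O)O)cc(OC)c1O | starting material
2 | methyl 4-hydroxy-3,5-dimethoxybenzoate | COC(=O)c1cc(OC)c(O)c(OC)c1 | intermediate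
3 | methyl 4-(benzyloxy)-3,5-dimethoxybenzoate | COC(=O)c1cc(OC)c(OCc2ccccc2)c(OC)c1 | intermediate
4 | methyl 4-(benzyloxy)-2,6-dibromo-3,5-dimethoxybenzoate | COC(=O)c1c(Br)c(OC)c(OCc2ccccc2)c(OC)c1Br | intermediate
5 | methyl 4-(benzyloxy)-2,3,5,6-tetramethoxybenzoate | COC(=O)c1c(OC)c(OC)c(OCc2ccccc2)c(OC)c1OC | intermediate
6 | 4-(benzyloxy)-2,3,5,6-tetramethoxybenzoic acid | OC(=O)c1c(OC)c(OC)c(OCc2ccccc2)c(OC)c1OC | intermediate
7 | 3,4,5-tris(benzyloxy)benzaldehyde | O=Cc1cc(OCc2ccccc2)c(OCc2ccccc2)c(OCc2ccccc2)c1 | starting material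
8 | 1,2,3-tris(benzyloxy)-5-ethynylbenzene | C#Cc1cc(OCc2ccccc2)c(OCc2ccccc2)c(OCc2ccccc2)c1 | intermediate
9 | 4-(benzyloxy)-2,3,5,6-tetramethoxybenzoyl chloride | O=C(Cl)c1c(OC)c(OC)c(OCc2ccccc2)c(OC)c1OC | intermediate
10 | 1-[4-(benzyloxy)-2,3,5,6-tetramethoxyphenyl]-3-[3,4,5-tris(benzyloxy)phenyl]prop-2-yn-1-one | COc1c(OC)c(OCc2ccccc2)c(OC)c(OC)c1C(=O)C#Cc1cc(OCc2ccccc2)c(OCc2ccccc2)c(OCc2ccccc2)c1 | intermediate
11 | 7-(benzyloxy)-3-iodo-5,6,8-trimethoxy-1-methyl-4-oxo-2-[3,4,5-tris(benzyloxy)phenyl]chromen-1-ium chloride | C[O+]1C(c2cc(OCc3ccccc3)c(OCc3ccccc3)c(OCc3ccccc3)c2)=C(I)C(=O)c2c(OC)c(OC)c(OCc3ccccc3)c(OC)c21.[Cl-] | intermediate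
12 | 7-(benzyloxy)-3-iodo-5,6,8-trimethoxy-2-[3,4,5-tris(benzyloxy)phenyl]chromen-4-one | COc1c(OCc2ccccc2)c(OC)c2oc(-c3cc(OCc4ccccc4)c(OCc4ccccc4)c(OCc4ccccc4)c3)c(I)c(=O)c2c1OC | intermediate
13 | [7-(benzyloxy)-5,6,8-trimethoxy-4-oxo-2-[3,4,5-tris(benzyloxy)phenyl]chromen-3-yl]magnesium chloride | COc1c(OCc2ccccc2)c(OC)c2oc(-c3cc(OCc4ccccc4)c(OCc4ccccc4)c(OCc4ccccc4)c3)c([Mg]Cl)c(=O)c2c1OC | intermediate
14 | dimethyl [7-(benzyloxy)-5,6,8-trimethoxy-4-oxo-2-[3,4,5-tris(benzyloxy)phenyl]chromen-3-yl]boronate | COc1c(OCc2ccccc2)c(OC)c2oc(-c3cc(OCc4ccccc4)c(OCc4ccccc4)c(OCc4ccccc4)c3)c(B(OC)OC)c(=O)c2c1OC | intermediate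
15 | 7-(benzyloxy)-3-hydroxy-5,6,8-trimethoxy-2-[3,4,5-tris(benzyloxy)phenyl]chromen-4-one | COc1c(OCc2ccccc2)c(OC)c2oc(-c3cc(OCc4ccccc4)c(OCc4ccccc4)c(OCc4ccccc4)c3)c(O)c(=O)c2c1OC | intermediate
16 | 7-(benzyloxy)-3,5,6,8-tetramethoxy-2-[3,4,5-tris(benzyloxy)phenyl]chromen-4-one | COc1c(OCc2ccccc2)c(OC)c2oc(-c3cc(OCc4ccccc4)c(OCc4ccccc4)c(OCc4ccccc4)c3)c(OC)c(=O)c2c1OC | intermediate
17 | dichloroaluminium 7-(benzyloxy)-3,6,8-trimethoxy-4-oxo-2-[3,4,5-tris(benzyloxy)phenyl]chromen-5-olate | COc1c(OCc2ccccc2)c(OC)c2oc(-c3cc(OCc4ccccc4)c(OCc4ccccc4)c(OCc4ccccc4)c3)c(OC)c(=O)c2c1O[Al](Cl)Cl | intermediate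
18 | 7-(benzyloxy)-5-hydroxy-3,6,8-trimethoxy-2-[3,4,5-tris(benzyloxy)phenyl]chromen-4-one | COc1c(OCc2ccccc2)c(OC)c2oc(-c3cc(OCc4ccccc4)c(OCc4ccccc4)c(OCc4ccccc4)c3)c(OC)c(=O)c2c1O | intermediate
19 | 5,7,3',4',5'-pentahydroxy-3,6,8-trimethoxyflavone | COc1c(O)c(OC)c2oc(-c3cc(O)c(O)c(O)c3)c(OC)c(=O)c2c1O | target

**Total step count:** 12
**Longest linear sequence:** 11 (steps 1–5 and 7–12)

**Steps most likely to fail**

**Step 8 (key step).**
- What may go wrong: electrophilic iodination of ring B at C2'/C6' in competition with activation of the alkyne. Plain addition of I–Cl across the triple bond is also possible, because the doubly ortho-substituted aryl ketone is twisted away from the alkyne and the methoxy oxygen may not take part. The Lewis-acidic interhalogen could also erode the benzyl ethers.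
- Fallback: ring closure and C3 functionalisation are separated. Setting out from 10, AlCl3 in MeCN removes one of the two equivalent ortho methyl groups under chelation to the ketone. This should give 1-[4-(benzyloxy)-2-hydroxy-3,5,6-trimethoxyphenyl]-3-[3,4,5-tris(benzyloxy)phenyl]prop-2-yn-1-one F1.
- Et2NH in DMF adds to the ynone, and the phenol displaces the amine from the enaminone (net 6-endo oxa-Michael closure). This gives the 3-unsubstituted flavone 7-(benzyloxy)-5,6,8-trimethoxy-2-[3,4,5-tris(benzyloxy)phenyl]chromen-4-one F2.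
- C3 lithiation with LDA at −78 °C, B(OMe)3 and then H2O2/AcOH install the 3-hydroxyl. The route is rejoined at 15.

**Step 9.**
- What may go wrong: ring opening of the C3 carbanion by anti elimination across C2–O1, proton capture before the borate is trapped, or addition of the Grignard reagent to the pyrone.
- Fallback: the carbanion is avoided altogether. Setting out from 12, Miyaura borylation (B2pin2, PdCl2(dppf), KOAc, dioxane, 80 °C) uses the same C3–I oxidative addition that serves other cross-couplings of 3-iodoflavones. It should give 7-(benzyloxy)-5,6,8-trimethoxy-3-(4,4,5,5-tetramethyl-1,3,2-dioxaborolan-2-yl)-2-[3,4,5-tris(benzyloxy)phenyl]chromen-4-one F3.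
- Oxidation with NaBO3·4H2O in THF/H2O at rt brings the material back to the route at 15.

**Step 4.**
- What may go wrong: stalling after the first substitution, reductive loss of bromine at the crowded positions, and uncontrolled cleavage of the hindered ester under hot methoxide.
- Fallback: the C–O bonds are formed on the free carboxylate, which delivers copper to both ortho C–Br bonds (Hurtley-type ortho-carboxylate activation). The hindered ester stage disappears. Setting out from 3, NaOH in aqueous MeOH gives 4-(benzyloxy)-3,5-dimethoxybenzoic acid F4.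
- Br2/NaOAc in AcOH then gives 4-(benzyloxy)-2,6-dibromo-3,5-dimethoxybenzoic acid F5.
- The sodium salt of F5 is treated with NaOMe and CuBr in MeOH/DMF at about 90 °C and then acidified in the cold. This returns to the route at 6 and bypasses steps 4 and 5.

**Further compounds**
F1 | step 8 | 1-[4-(benzyloxy)-2-hydroxy-3,5,6-trimethoxyphenyl]-3-[3,4,5-tris(benzyloxy)phenyl]prop-2-yn-1-one | O=C(C#Cc1cc(OCc2ccccc2)c(OCc2ccccc2)c(OCc2ccccc2)c1)c1c(O)c(OC)c(OCc2ccccc2)c(OC)c1OC
F2 | step 8 | 7-(benzyloxy)-5,6,8-trimethoxy-2-[3,4,5-tris(benzyloxy)phenyl]chromen-4-one | COc1c(OCc2ccccc2)c(OC)c2oc(-c3cc(OCc4ccccc4)c(OCc4ccccc4)c(OCc4ccccc4)c3)cc(=O)c2c1OC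
F3 | step 9 | 7-(benzyloxy)-5,6,8-trimethoxy-3-(4,4,5,5-tetramethyl-1,3,2-dioxaborolan-2-yl)-2-[3,4,5-tris(benzyloxy)phenyl]chromen-4-one | COc1c(OCc2ccccc2)c(OC)c2oc(-c3cc(OCc4ccccc4)c(OCc4ccccc4)c(OCc4ccccc4)c3)c(B3OC(C)(C)C(C)(C)O3)c(=O)c2c1OC
F4 | step 4 | 4-(benzyloxy)-3,5-dimethoxybenzoic acid | OC(=O)c1cc(OC)c(OCc2ccccc2)c(OC)c1
F5 | step 4 | 4-(benzyloxy)-2,6-dibromo-3,5-dimethoxybenzoic acid | OC(=O)c1c(Br)c(OC)c(OCc2ccccc2)c(OC)c1Br
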